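**Plan**

- Naming: ring A is the methyl-bearing benzoyl ring; going round it, its carbons are called by what they carry in the target: methyl carbon, unsubstituted carbon, hydroxyl carbon, carboxyl-bearing carbon, ether carbon, acyl-bearing carbon. Ring B is the phthalide arene: ester-oxygen carbon, hydroxymethyl carbon, hydroxyl carbon, lactone-carbonyl carbon, lactone-methylene carbon, ether carbon.
- Enabling feature: in ring A the ether carbon and the carboxyl-bearing carbon are neighbours. The diaryl ether C–O bond and the C–CO2H bond are therefore cut together, back to an aryne across these two carbons (masked as SiMe3 on the carboxyl-bearing carbon and OTf on the ether carbon) that the ester holds next to ring B. The ester C(=O)–O bond is cut next, giving ring A acid 11 and ring B phenol 19.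
- Forward: 11 comes from 3-methoxy-5-methylphenol by two carbamate-directed lithiations run in one flask. 19 comes from methyl 4-(benzyloxy)-2-hydroxybenzoate: the dioxine acetal ring first, then the lactone ring by C–H methylenation. After esterification the ring B ether oxygen is unveiled from a formyl group, which fixes the ester on the right oxygen.
- The seven-membered ring closes in step 15 with fluoride under CO2. One BCl3 step then frees both phenols and the alcohol.
- Stereochemistry: the target has no stereocentre and no stereogenic double bond, so nothing has to be set.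

Key step: step 15

Remark on the chemistry: the ring B ether oxygen enters the key step as its tert-butyldimethylsilyl ether, so that fluoride liberates the phenoxide without leaving an acidic proton beside the aryl anion.

**Route**

Step 1
Reactants: 1 3-methoxy-5-methylphenol
Product: 2 3-methoxy-5-methylphenyl N-isopropylcarbamate
Conditions: i-PrNCO, Et3N (cat.), CH2Cl2, rt
Reagents that add atoms: isopropyl isocyanate, CC(C)N=C=O
Why: Amine-catalysed addition of the phenol to the isocyanate (carbamoylation) should give the carbamate, an ortho-directing group that mild base can remove later.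

Step 2
Reactants: 2 3-methoxy-5-methylphenyl N-isopropylcarbamate
Product: 8 benzyl 2-[(isopropylcarbamoyl)oxy]-4-methoxy-6-methyl-3-(trimethylsilyl)benzoate, via N-silyl carbamate 3 (not isolated), via first aryllithium 4 (not isolated), via bis-silyl carbamate 5 (not isolated), via second aryllithium 6 (not isolated), via N-silyl benzyl ester 7 (not isolated)
Conditions: TMSOTf, TMEDA, Et2O, 0 °C to rt; n-BuLi (2 equiv), TMEDA, −78 °C; TMSCl (1 equiv), −78 to −40 °C; s-BuLi, TMEDA, −78 °C; ClCO2Bn, −78 °C to rt; aq. NaHSO4
Reagents that add atoms: chlorotrimethylsilane, C[Si](C)(C)Cl; benzyl chloroformate, O=C(Cl)OCc1ccccc1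
Why: Iterative directed ortho-metalation of the carbamate, its N–H masked in situ by silylation, should first lithiate the most acidic ring carbon, flanked by the carbamate oxygen and the methoxy group (the future carboxyl-bearing carbon of ring A), where the chlorosilane places silicon, and with that site blocked the second lithiation can only take the other carbon beside the carbamate (the future acyl-bearing carbon), which the chloroformate acylates to the benzyl ester.

Step 3
Reactants: 8 benzyl 2-[(isopropylcarbamoyl)oxy]-4-methoxy-6-methyl-3-(trimethylsilyl)benzoate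
Product: 10 benzyl 4-methoxy-6-methyl-2-(trifluoromethanesulfonyloxy)-3-(trimethylsilyl)benzoate, via phenol 9 (not isolated)
Conditions: DBU, Et2NH, MeCN, 40 °C; then PhNTf2, rt
Reagents that add atoms: N-phenylbis(trifluoromethanesulfonimide), O=S(=O)(N(c1ccccc1)S(=O)(=O)C(F)(F)F)C(F)(F)F
Why: Base-induced E1cB loss of isopropyl isocyanate (trapped by diethylamine) frees the hindered phenoxide, which is triflated in the same flask, the usual one-pot carbamate-to-triflate route to 2-silylaryl triflates.

Step 4
Reactants: 10 benzyl 4-methoxy-6-methyl-2-(trifluoromethanesulfonyloxy)-3-(trimethylsilyl)benzoate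
Product: 11 4-methoxy-6-methyl-2-(trifluoromethanesulfonyloxy)-3-(trimethylsilyl)benzoic acid
Conditions: H2 (1 atm), Pd/C, EtOAc, rt
Reagents that add atoms: none
Why: Hydrogenolysis of the benzyl ester under neutral conditions should leave aryl triflate and arylsilane untouched and release the ring A acid.

Step 5
Reactants: 12 methyl 4-(benzyloxy)-2-hydroxybenzoate
Product: 13 methyl 4-(benzyloxy)-3-formyl-2-hydroxybenzoate
Conditions: MgCl2, Et3N, (CH2O)n, MeCN, reflux
Reagents that add atoms: formaldehyde (from paraformaldehyde), C=O
Why: Magnesium-mediated ortho-formylation of phenols (Casnati–Skattebøl reaction) delivers formaldehyde through the magnesium phenoxide to the only free ortho carbon, between the hydroxyl and benzyloxy groups (the future hydroxymethyl carbon of ring B), so the para position stays unsubstituted.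

Step 6
Reactants: 13 methyl 4-(benzyloxy)-3-formyl-2-hydroxybenzoate
Product: 14 methyl 4-(benzyloxy)-2-hydroxy-3-(hydroxymethyl)benzoate
Conditions: NaBH4, THF/MeOH, 0 °C
Reagents that add atoms: none
Why: Borohydride reduction of the aryl aldehyde at 0 °C is far faster than attack on the methyl ester and should give the benzylic alcohol.

Step 7
Reactants: 14 methyl 4-(benzyloxy)-2-hydroxy-3-(hydroxymethyl)benzoate
Product: 15 methyl 5-(benzyloxy)-2,2-dimethyl-4H-1,3-benzodioxine-8-carboxylate
Conditions: 2,2-dimethoxypropane, TsOH·H2O (cat.), acetone, rt
Reagents that add atoms: 2,2-dimethoxypropane, COC(C)(C)OC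
Why: Acid-catalysed transacetalisation ties the phenol oxygen and the neighbouring hydroxymethyl group into a six-membered isopropylidene acetal, the only cyclic acetal possible while the other phenol oxygen is still benzylated.

Step 8
Reactants: 15 methyl 5-(benzyloxy)-2,2-dimethyl-4H-1,3-benzodioxine-8-carboxylate
Product: 16 5-(benzyloxy)-2,2-dimethyl-4H-1,3-benzodioxine-8-carboxylic acid
Conditions: LiOH, THF/MeOH/H2O, 50 °C; then 1 M HCl to pH 4, 0 °C
Reagents that add atoms: lithium hydroxide (hydroxide oxygen becomes the carboxyl OH), [Li+].[OH-]
Why: Saponification gives the free acid needed as directing group, and acetal and benzyl ether are stable to base while the careful acidification spares the acetal.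

Step 9
Reactants: 16 5-(benzyloxy)-2,2-dimethyl-4H-1,3-benzodioxine-8-carboxylic acid
Product: 17 5-(benzyloxy)-7-hydroxy-6-(hydroxymethyl)isobenzofuran-1(3H)-one 7-O,6-CH2O-isopropylidene acetal
Conditions: Pd(OAc)2 (10 mol %), K2HPO4, CH2Br2, 140 °C, sealed tube
Reagents that add atoms: dibromomethane, BrCBr
Why: Carboxylate-directed ortho C–H palladation by divalent palladium, alkylation with the dihalomethane and displacement of the second bromide by the carboxylate (C–H alkylation/lactonisation of benzoic acids) should build the phthalide ring at the only free ortho carbon, the future lactone-methylene carbon of ring B.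

Step 10
Reactants: 17 5-(benzyloxy)-7-hydroxy-6-(hydroxymethyl)isobenzofuran-1(3H)-one 7-O,6-CH2O-isopropylidene acetal
Product: 18 5,7-dihydroxy-6-(hydroxymethyl)isobenzofuran-1(3H)-one 7-O,6-CH2O-isopropylidene acetal
Conditions: H2 (1 atm), Pd/C, EtOAc, rt
Reagents that add atoms: none
Why: Hydrogenolysis cleaves the aryl O–benzyl bond quickly at ambient pressure, before the hindered cyclic benzylic C–O bonds of lactone and acetal react, and frees the phenol that will carry the ester.

Step 11
Reactants: 18 5,7-dihydroxy-6-(hydroxymethyl)isobenzofuran-1(3H)-one 7-O,6-CH2O-isopropylidene acetal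
Product: 19 4-formyl-5,7-dihydroxy-6-(hydroxymethyl)isobenzofuran-1(3H)-one 7-O,6-CH2O-isopropylidene acetal
Conditions: MgCl2, Et3N, (CH2O)n, MeCN, reflux
Reagents that add atoms: formaldehyde (from paraformaldehyde), C=O
Why: A second Casnati–Skattebøl ortho-formylation can only reach the last unsubstituted ring carbon, ortho to the free phenol (the future ether carbon of ring B), and so plants a latent oxygen there.

Step 12
Reactants: 11 4-methoxy-6-methyl-2-(trifluoromethanesulfonyloxy)-3-(trimethylsilyl)benzoic acid; 19 4-formyl-5,7-dihydroxy-6-(hydroxymethyl)isobenzofuran-1(3H)-one 7-O,6-CH2O-isopropylidene acetal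
Product: 21 depside aldehyde (5-O-[4-methoxy-6-methyl-2-(trifluoromethanesulfonyloxy)-3-(trimethylsilyl)benzoyl] ester of 19), via acid chloride 20 (not isolated)
Conditions: 11, 1-chloro-N,N,2-trimethylprop-1-en-1-amine, CH2Cl2, 0 °C to rt; then 19, Et3N, DMAP (cat.), CH2Cl2, 0 °C to rt
Reagents that add atoms: none
Why: Neutral conversion of the hindered acid into its chloride and DMAP-catalysed acylation (nucleophilic catalysis) of the only phenol present put the ester on the correct ring B oxygen without regiochemical ambiguity, since the neighbouring ring carbon still carries carbon and not oxygen.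

Step 13
Reactants: 21 depside aldehyde
Product: 23 depside phenol (ester 21 with a hydroxyl in place of the formyl group), via aryl formate 22 (not isolated)
Conditions: mCPBA, Na2HPO4, CH2Cl2, 0 °C to rt; then NaHCO3, MeOH, 0 °C
Reagents that add atoms: 3-chloroperoxybenzoic acid, O=C(OO)c1cccc(Cl)c1
Why: Baeyer–Villiger (Dakin-type) oxidation of the aryl aldehyde, with aryl migration favoured by the para alkoxy oxygen of the acetal, gives the aryl formate, which brief methanolysis cleaves under conditions too mild to move the hindered aroyl group.

Step 14
Reactants: 23 depside phenol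
Product: 24 depside silyl ether (tert-butyldimethylsilyl ether of 23)
Conditions: TBSCl, imidazole, DMF, 0 °C to rt
Reagents that add atoms: tert-butylchlorodimethylsilane, CC(C)(C)[Si](C)(C)Cl
Why: Silylation of the phenol removes the only acidic proton and turns the ring B ether oxygen into a fluoride-labile phenoxide precursor.

Step 15
Reactants: 24 depside silyl ether
Product: 27 depsidone carboxylic acid (ring A methyl ether; ring B isopropylidene acetal retained), via aryne phenoxide 25 (not isolated), via aryl potassium 26 (not isolated)
Conditions: KF, 18-crown-6, THF (0.01 M), CO2 (1 atm), 0 °C to rt; then 1 M HCl, 0 °C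
Reagents that add atoms: carbon dioxide, O=C=O
Why: Proposed new method: fluoride cleaves the aryl silyl ether to the ring B phenoxide and attacks the trimethylsilyl group of ring A, so that loss of triflate from the neighbouring carbon gives the aryne 25 across the carboxyl-bearing and ether carbons of ring A; the phenoxide, held in place by the ester, adds to the ether carbon and the aryl anion 26 left on the carboxyl-bearing carbon is carboxylated by CO2, which forms the diaryl ether C–O bond and the C–CO2H bond in one operation. The closest known reactions are three-component couplings of arynes from 2-silylaryl triflates with nitrogen nucleophiles (aminosilanes, imines) and CO2, and the intramolecular addition of phenols to arynes. The seven-membered ring closes by 7-exo-dig addition of oxygen to the aryne, and no stereocentre is formed. The step needs attack at the ether carbon and not at the carboxyl-bearing carbon, which is secured because the tether cannot reach the latter and because the adjacent methoxy group polarises the aryne so that negative charge builds up on the carbon beside it. It also needs carboxylation to outrun protonation, which is why the phenol is delivered as a silyl ether in an aprotic medium saturated with CO2, and it needs the aroyl group to stay on its ring B oxygen, which the doubly ortho-substituted carbonyl should ensure by resisting attack of the neighbouring phenoxide.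

Step 16
Reactants: 27 depsidone carboxylic acid
Product: 28 Conneotricone
Conditions: BCl3, CH2Cl2, −78 to 0 °C; then H2O/THF, 0 °C
Reagents that add atoms: none
Why: Lewis-acid dealkylation with BCl3 cleaves the ring A methyl ether through chelation with the neighbouring carboxyl group and opens the isopropylidene acetal at its ketal carbon, not at the benzylic carbon, so aqueous work-up should release both phenols and the hydroxymethyl group while aryl ester, lactone and diaryl ether survive.

**Compound list**

1 | 3-methoxy-5-methylphenol | Cc1cc(O)cc(OC)c1 | starting material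
2 | 3-methoxy-5-methylphenyl N-isopropylcarbamate | Cc1cc(OC)cc(OC(=O)NC(C)C)c1 | intermediate
3 | N-trimethylsilyl derivative of 2 | Cc1cc(OC)cc(OC(=O)N(C(C)C)[Si](C)(C)C)c1 | intermediate (not isolated)
4 | 2-lithio derivative of 3 (lithium between carbamate oxygen and methoxy group) | [Li]c1c(OC)cc(C)cc1OC(=O)N(C(C)C)[Si](C)(C)C | intermediate (not isolated)
5 | 3-methoxy-5-methyl-2-(trimethylsilyl)phenyl N-isopropyl-N-(trimethylsilyl)carbamate | Cc1cc(OC)c([Si](C)(C)C)c(OC(=O)N(C(C)C)[Si](C)(C)C)c1 | intermediate (not isolated)
6 | 6-lithio derivative of 5 (lithium between carbamate oxygen and methyl group) | Cc1cc(OC)c([Si](C)(C)C)c(OC(=O)N(C(C)C)[Si](C)(C)C)c1[Li] | intermediate (not isolated)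
7 | N-trimethylsilyl derivative of 8 | Cc1cc(OC)c([Si](C)(C)C)c(OC(=O)N(C(C)C)[Si](C)(C)C)c1C(=O)OCc1ccccc1 | intermediate (not isolated)
8 | benzyl 2-[(isopropylcarbamoyl)oxy]-4-methoxy-6-methyl-3-(trimethylsilyl)benzoate | Cc1cc(OC)c([Si](C)(C)C)c(OC(=O)NC(C)C)c1C(=O)OCc1ccccc1 | intermediate
9 | benzyl 2-hydroxy-4-methoxy-6-methyl-3-(trimethylsilyl)benzoate | Cc1cc(OC)c([Si](C)(C)C)c(O)c1C(=O)OCc1ccccc1 | intermediate (not isolated)
10 | benzyl 4-methoxy-6-methyl-2-(trifluoromethanesulfonyloxy)-3-(trimethylsilyl)benzoate | Cc1cc(OC)c([Si](C)(C)C)c(OS(=O)(=O)C(F)(F)F)c1C(=O)OCc1ccccc1 | intermediate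
11 | 4-methoxy-6-methyl-2-(trifluoromethanesulfonyloxy)-3-(trimethylsilyl)benzoic acid (ring A acid) | Cc1cc(OC)c([Si](C)(C)C)c(OS(=O)(=O)C(F)(F)F)c1C(=O)O | intermediate
12 | methyl 4-(benzyloxy)-2-hydroxybenzoate | COC(=O)c1ccc(OCc2ccccc2)cc1O | starting material
13 | methyl 4-(benzyloxy)-3-formyl-2-hydroxybenzoate | COC(=O)c1ccc(OCc2ccccc2)c(C=O)c1O | intermediate
14 | methyl 4-(benzyloxy)-2-hydroxy-3-(hydroxymethyl)benzoate | COC(=O)c1ccc(OCc2ccccc2)c(CO)c1O | intermediate
15 | methyl 5-(benzyloxy)-2,2-dimethyl-4H-1,3-benzodioxine-8-carboxylate | COC(=O)c1ccc(OCc2ccccc2)c2COC(C)(C)Oc12 | intermediate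
16 | 5-(benzyloxy)-2,2-dimethyl-4H-1,3-benzodioxine-8-carboxylic acid | O=C(O)c1ccc(OCc2ccccc2)c2COC(C)(C)Oc12 | intermediate
17 | 5-(benzyloxy)-7-hydroxy-6-(hydroxymethyl)isobenzofuran-1(3H)-one 7-O,6-CH2O-isopropylidene acetal | O=C1OCc2cc(OCc3ccccc3)c3COC(C)(C)Oc3c12 | intermediate
18 | 5,7-dihydroxy-6-(hydroxymethyl)isobenzofuran-1(3H)-one 7-O,6-CH2O-isopropylidene acetal | O=C1OCc2cc(O)c3COC(C)(C)Oc3c12 | intermediate
19 | 4-formyl-5,7-dihydroxy-6-(hydroxymethyl)isobenzofuran-1(3H)-one 7-O,6-CH2O-isopropylidene acetal (ring B phenol) | O=C1OCc2c(C=O)c(O)c3COC(C)(C)Oc3c12 | intermediate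
20 | 4-methoxy-6-methyl-2-(trifluoromethanesulfonyloxy)-3-(trimethylsilyl)benzoyl chloride | Cc1cc(OC)c([Si](C)(C)C)c(OS(=O)(=O)C(F)(F)F)c1C(Cl)=O | intermediate (not isolated)
21 | depside aldehyde: ester of acid 11 on the 5-hydroxyl of 19, formyl on the neighbouring ring B carbon | Cc1cc(OC)c([Si](C)(C)C)c(OS(=O)(=O)C(F)(F)F)c1C(=O)Oc1c(C=O)c2COC(=O)c2c2OC(C)(C)OCc12 | intermediate
22 | depside aryl formate: 21 with a formyloxy group in place of the formyl group | Cc1cc(OC)c([Si](C)(C)C)c(OS(=O)(=O)C(F)(F)F)c1C(=O)Oc1c(OC=O)c2COC(=O)c2c2OC(C)(C)OCc12 | intermediate (not isolated)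
23 | depside phenol: trimethylsilyl and triflate on adjacent ring A carbons, free hydroxyl on the ring B ether carbon | Cc1cc(OC)c([Si](C)(C)C)c(OS(=O)(=O)C(F)(F)F)c1C(=O)Oc1c(O)c2COC(=O)c2c2OC(C)(C)OCc12 | intermediate
24 | depside silyl ether: tert-butyldimethylsilyl ether of 23 (key-step precursor) | Cc1cc(OC)c([Si](C)(C)C)c(OS(=O)(=O)C(F)(F)F)c1C(=O)Oc1c(O[Si](C)(C)C(C)(C)C)c2COC(=O)c2c2OC(C)(C)OCc12 | intermediate
25 | ring A aryne carrying the potassium phenoxide of ring B | CC1=C(C(=O)Oc2c([O-])c3COC(=O)c3c3OC(C)(C)OCc23)C#CC(OC)=C1.[K+] | intermediate (not isolated)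
26 | cyclised depsidone with potassium on the ring A carboxyl-bearing carbon | Cc1cc(OC)c([K])c2c1C(=O)Oc1c3COC(C)(C)Oc3c3C(=O)OCc3c1O2 | intermediate (not isolated)
27 | depsidone carboxylic acid (ring A methyl ether, ring B isopropylidene acetal; key-step product) | Cc1cc(OC)c(C(=O)O)c2c1C(=O)Oc1c3COC(C)(C)Oc3c3C(=O)OCc3c1O2 | intermediate
28 | Conneotricone | Cc1cc(O)c(C(=O)O)c2c1C(=O)Oc1c(CO)c(O)c3c(c1O2)COC3=O | target

**Count and risks**

Total step count: 16. Longest linear sequence: 12 steps (12 to 28, steps 5 to 11 and 12 to 16). The ring A branch is 4 steps to acid 11.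

Steps most likely to fail:

1. Step 15 (new method). The aryl anion may pick up a proton, from traces of water or from the lactone methylene across the new ether, before it meets CO2. Alternatively the aroyl group may shift to the freshly freed neighbouring phenoxide before the aryne has formed. The fallback uses known chemistry only, sets out from phenol 23 and returns at 27; the triflate is kept as an electrophile instead of being turned into an aryne. Palladium-catalysed intramolecular C–O coupling of the aryl triflate with the neighbouring ring B phenol (Pd2(dba)3 as source of zerovalent palladium, t-BuXPhos, K3PO4, toluene, 90 °C; no fluoride, so silicon stays) should give the trimethylsilyl depsidone F1. Ipso-iododesilylation with ICl in CH2Cl2 at 0 °C turns the silicon marker into the aryl iodide F2. Iodine–magnesium exchange with i-PrMgCl·LiCl in THF at −40 °C, where aryl ester and lactone are tolerated, gives the arylmagnesium chloride F3, and a CO2 quench with acidic work-up then gives acid 27. This fallback cures proton capture; the phosphate base does not remove the risk of aroyl shift.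

2. Step 9. C–H palladation next to the carboxylate may be too slow on this crowded, electron-rich ring, so that O-alkylation of the carboxylate by dibromomethane or decomposition at 140 °C takes over. The fallback sets out from acid 16 and returns at 17. Carboxylate-directed ortho-lithiation of the unprotected acid at the same carbon (s-BuLi, TMEDA, THF, −90 °C) and a DMF quench give the ring-closed form of the formyl acid, the racemic hydroxyphthalide F4. NaBH4 in MeOH reduces it through its open formyl carboxylate form to the hydroxy acid F5, and acidification to pH 4 lets this lactonise to 17.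

3. Step 13. Hydrogen may migrate instead of the aryl group in the peracid adduct of this doubly ortho-substituted aldehyde, giving over-oxidation to the acid, or the aroyl group may move while the formate is cleaved. The fallback sets out from aldehyde 19 and returns at 23 by moving the oxidation in front of the coupling. Dakin oxidation of 19 (30% H2O2, catalytic diphenyl diselenide, CH2Cl2) gives the aryl formate F6, which aqueous NaHCO3 hydrolyses to the catechol F7. Monoacylation with acid chloride 20 (made from acid 11 as in step 12) and one equivalent of i-Pr2NEt at −20 °C should then occur at the more acidic hydroxyl, para to the lactone carbonyl, as in the selective functionalisation of the 4-hydroxyl of 3,4-dihydroxybenzaldehyde, and deliver 23.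

Further compounds
F1 | step 15 | trimethylsilyl depsidone (silicon on the ring A carboxyl-bearing carbon; methyl ether and isopropylidene acetal retained) | Cc1cc(OC)c([Si](C)(C)C)c2c1C(=O)Oc1c3COC(C)(C)Oc3c3C(=O)OCc3c1O2
F2 | step 15 | iodo depsidone (iodine on the ring A carboxyl-bearing carbon; methyl ether and isopropylidene acetal retained) | Cc1cc(OC)c(I)c2c1C(=O)Oc1c3COC(C)(C)Oc3c3C(=O)OCc3c1O2
F3 | step 15 | arylmagnesium chloride from F2 (magnesium on the ring A carboxyl-bearing carbon) | Cc1cc(OC)c([Mg]Cl)c2c1C(=O)Oc1c3COC(C)(C)Oc3c3C(=O)OCc3c1O2
F4 | step 9 | racemic 3-hydroxy derivative of 17 (hydroxyphthalide, ring-closed formyl acid) | O=C1OC(O)c2cc(OCc3ccccc3)c3COC(C)(C)Oc3c12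
F5 | step 9 | 5-(benzyloxy)-7-(hydroxymethyl)-2,2-dimethyl-4H-1,3-benzodioxine-8-carboxylic acid (hydroxy acid) | O=C(O)c1c(CO)cc(OCc2ccccc2)c2COC(C)(C)Oc12
F6 | step 13 | 4-(formyloxy)-5,7-dihydroxy-6-(hydroxymethyl)isobenzofuran-1(3H)-one 7-O,6-CH2O-isopropylidene acetal (aryl formate) | O=COc1c(O)c2COC(C)(C)Oc2c2C(=O)OCc12
F7 | step 13 | 4,5,7-trihydroxy-6-(hydroxymethyl)isobenzofuran-1(3H)-one 7-O,6-CH2O-isopropylidene acetal (catechol) | O=C1OCc2c(O)c(O)c3COC(C)(C)Oc3c12
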